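## Structural features

The target is an eight-ring phlorotannin in which all rings are benzene rings, joined only by diaryl ether oxygens and two biaryl bonds. The central ring C is 1,2,3,5-tetraoxygenated: C6 carries the ether to the chlorinated ring E (4-chloro-3,5-dihydroxyphenyl), C1 and C5 carry two identical arms, and C3 a free hydroxyl. In each arm ring B is bound through B4–O to ring C and bears hydroxyls at B3 and B5, the ether B1–O–A1 to a 2,4,6-trihydroxyphenyl ring A, hydrogen at B2 and, at B6, a carbon-bound 2,4,6-trihydroxyphenyl ring D. There is no stereocentre, so none stand next to each other; the two B6–D1 axes are tetra-ortho-substituted, but ring D is symmetric about its axis and no atropisomers exist. Fragile features are the nineteen free phenols (air- and base-sensitive once unmasked) and the single aryl chloride on ring E, which rules out hydrogenolysis and is a possible site for palladium insertion. The real difficulty is that every ether has one carbon flanked by two oxygen substituents (A1, B4, C6) and that ring B is pentasubstituted, with four oxygens and one aryl group in a fixed order. The key step exploits the neighbourhood B5(O)–B6–B1: a B1–B6 aryne is polarised by the oxygen at B5, so the oxygen of a ring A phenol, which cannot be arylated at A1 by ordinary substitution, bonds to B1.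

## Logic of the disconnections

**35 from 34.** The nineteen O–CH3 bonds are cut last. Methyl is the one permanent mask because it survives organolithium, fluoride, acid, iodine and palladium steps and because the methylated building blocks are at hand. The gain is that every earlier intermediate is a neutral ether that can be chromatographed. The forward step must cleave all ethers with a boron Lewis acid without touching diaryl ethers, biaryl bonds or the chloride, and the product must be isolated without air.

**34 from 32 and 33.** The two B6–D1 bonds are cut. This removes both rings D in one symmetric operation and leaves a six-ring dihalide and a simple ring D nucleophile. The forward step is a tetra-ortho-substituted biaryl coupling that has to spare the ring E chloride.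

**32 back to 29 (through 31 and 30).** The C–I bonds at B6 and the O–methyl bonds at B3 and B5 are cut, and those two oxygens go back to acetal protection. The reason is that only free phenols on ring B distinguish it from the four other electron-rich rings towards an electrophile. In 30 the positions B2 and B6 are equivalent, so the forward iodination needs one iodine per ring B and none elsewhere, but no direction within the ring.

**29 from 24 and 27 (key disconnection).** The two B1–O bonds are cut with inverted polarity: B1 becomes the electrophilic end of a B1–B6 aryne and A1 keeps its oxygen as a nucleophile. A1 is flanked by two oxygens and has no activating group, so ring A cannot be the electrophile. The gain is a symmetric four-ring core and a one-step ring A building block. The forward step needs regiocontrol in the addition to an unsymmetrical aryne, which the B5 oxygen next to B6 supplies, and fast protonation at B6.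

**24 from 17 (through 22 and 18).** The C–Si bonds at B6 and the O–S bonds at B1 are cut. Both groups hang on the B1 oxygen: as a carbamate it directs metalation to the neighbouring carbon, and after removal of the carbamate it becomes the leaving group. The gain is a core with two plain phenols. The forward steps must metalate only between the carbamate and the acetal oxygen, once per ring, and must unmask the phenol without losing silicon.

**17 from 14 and 6 (through 15).** The two B4–O bonds are cut; the B1 oxygens are traced back to formyl groups. A para-formyl group makes the flanked carbon B4 electrophilic towards the C1 and C5 phenoxides and is later turned into the B1 hydroxyl by oxygen insertion. The gain is that both rings B come from one small fluoroarene. The forward step is a double substitution at a carbon flanked by two acetal oxygens.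

**14 from 9 and 6 (through 10, 12, 13).** The C6–O bond is cut in the same way, and the C3 oxygen is traced back to the formyl group. The gain is that ring C and ring B come from the same building block; the price is one methylation and one acetal cleavage to expose C1 and C5.

**6 from 1 (through 2, 3); 9 from 7; 27 from 25.** In 6 the C–F bond is cut: the carbon between two acetal oxygens is the most acidic on the ring, so the fluoride is introduced by metalation and an electrophilic fluorine source. In 9 the C–O bond is cut to the one unhindered C–H of 7. In 27 the C–O bond is cut back to a formyl group.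

## Other disconnections considered

**Alternative 1:** The cut is made inside each ring D, at D1–D2, so that ring D is unfolded into a benzylic 3,5-dioxohexanoate chain on B6 (A2). In the forward direction an alkoxide base would let the benzylic carbon of each chain of A2 attack its own ester carbonyl, a Claisen-type six-membered closure, and the triones would enolise to the two phloroglucinol rings of A1.
- In its favour: the crowded B6–D1 bond is present from the start as an ordinary benzylic bond, no palladium meets the ring E chloride, and rings D are born as free phenols, so thirteen rather than nineteen methyl ethers remain to be cleaved. On these three points it is better than the chosen plan.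
- Against it here: the benzylic methylene is the least acidic of the three methylenes of the chain, so the closure competes with lactonisation through the enol oxygen and with aldol-type foldings. The chain must also be attached to B6 of a ring B that already carries rings A and C, which needs the same B1–O bond formation and the same functionalisation of B6 as the chosen route, followed by chain building on both arms.
- Comparison: in structure the two plans share the problem of ring B and differ only in how ring D arrives. In mechanism the folding is driven by aromatisation and needs no catalyst (equal or better in simplicity), but its regiochemistry rests on the least favoured enolate. In step economy it replaces the coupling step by at least four chain-building steps and is longer.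

**Alternative 2:** Each ring B is cut at B5–B6 and B1–B2 into a four-carbon cyclobutenone on the core (B2 to B5, compound A4) and a two-carbon ynol ether that carries rings A and D (A5). Heating A4 with two equivalents of A5 would open each cyclobutenone to a vinylketene, add the alkyne by [2+2] cycloaddition, and after four-electron ring opening and six-electron ring closure give both rings B of A3 as phenols (Danheiser benzannulation).
- In its favour: one operation assembles the whole pentasubstituted ring with its three neighbours in an order fixed by the mechanism. No aryne, silyl triflate, iodination or hindered cross-coupling is needed, and the B5 hydroxyl is set free apart from B3. In convergence and in the number of operations on the full core it is better than the chosen plan.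
- Against it here: A4 needs two 4-aryloxy-3-ethoxycyclobutenones built on the phenols of 14. A5 is an aryl aryloxy alkyne of a 2,6-disubstituted phenol with a 2,6-disubstituted aryl on the nucleophilic carbon, a hindered and heat-sensitive partner. Both annulations must succeed on one molecule at the temperature of cyclobutenone opening.
- Comparison: in structure the alternative solves the crowding of ring B in the ring-forming event, whereas the chosen plan decorates a ring that exists. In mechanism a pericyclic cascade with a little-tested substitution pattern stands against an ionic aryne addition with well-understood regiocontrol. In step economy the two are about equal if A5 is reachable in three steps; the choice rests on the lower risk of the aryne partners.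

**Alternative 3:** Ring C is cut at C1–C2 and C4–C5 into the aryloxymalonate A7 (C1, C6, C5 with the ring E ether in place) and the acetonedicarboxylate A8 (C2, C3, C4). Two Claisen acylations under alkoxide base would close the six-membered ring, which aromatises to the trihydroxyisophthalate A6; saponification and decarboxylation would lead to the triol A9.
- In its favour: the most hindered ether of the core (C6–O–E) is made by simple O-alkylation of 9 before ring C exists, with cheap reagents and without 6. On this bond it is better than the chosen plan.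
- Against it here: A6 carries two ester groups that must be removed. The three hydroxyls of A9 must be told apart so that C3 alone is capped (14 is its C3 methyl ether). An α-aryloxymalonate is a slow twofold acyl donor. The alternative leaves the arms untouched, so the aryne step is still needed.
- Comparison: in structure it builds the ring that the chosen plan takes in oxidised form from 6. In mechanism a condensation driven by aromatisation stands against substitution at a flanked fluoroarene. In step economy both need four steps from 9 to 14, so they are equal; the selectivity problem at A9 decides against it.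

Key step: step 15

Remark 1: the structures of 24 and 29 agree atom for atom with 35 and need no correction; compounds 1, 7, 25 and 33 are taken as purchasable.
Remark 2: in 29 and 30 the positions B2 and B6 are equivalent by the local symmetry of ring B, so the iodination needs stoichiometric control (one iodine per ring B) and selectivity for the phenolic rings, not direction within ring B.
Remark 3: the precursor design is refined in two ways: the B1 carbamate is N-isopropyl, so it comes off by amine-induced elimination in the flask of the triflation, and fluoroaldehyde 6 is made by lithiation–fluorination of a 3,5-dioxygenated benzaldehyde, which avoids exchanging the 4-oxygen of a gallate for fluorine.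

## Route

Step 1
Reactants: 1 3,5-dihydroxybenzaldehyde
Product: 2 3,5-bis(methoxymethoxy)benzaldehyde
Conditions: MOMCl, i-Pr2NEt, CH2Cl2, 0 °C to rt
Reagents that add atoms: chloromethyl methyl ether, COCCl
Why: Base-mediated O-alkylation of both phenols (acetal-forming Williamson reaction); the MOM ethers later direct lithiation and are removable by acid in the presence of methyl ethers.

Step 2
Reactants: 2 3,5-bis(methoxymethoxy)benzaldehyde
Product: 3 1-(dimethoxymethyl)-3,5-bis(methoxymethoxy)benzene
Conditions: HC(OMe)3, MeOH, PPTS (cat.), rt; Et3N quench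
Reagents that add atoms: trimethyl orthoformate, COC(OC)OC; methanol, CO
Why: Acid-catalysed acetalisation with the orthoformate as water scavenger; pyridinium tosylate at room temperature should be too weak to exchange aryl MOM ethers, and the acetal makes the formyl carbon inert to butyllithium.

Step 3
Reactants: 3 1-(dimethoxymethyl)-3,5-bis(methoxymethoxy)benzene
Product: 6 4-fluoro-3,5-bis(methoxymethoxy)benzaldehyde, via aryllithium 4 (not isolated), via fluoro acetal 5 (not isolated)
Conditions: n-BuLi, THF, 0 °C; NFSI, −78 °C to rt; then PPTS, acetone–H2O, rt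
Reagents that add atoms: N-fluorobenzenesulfonimide, O=S(=O)(c1ccccc1)N(F)S(=O)(=O)c1ccccc1; water, O
Why: Directed ortho-metalation should occur at the carbon flanked by the two MOM ethers (cooperative directing groups), the aryllithium is fluorinated by the N–F reagent, and the dimethyl acetal is hydrolysed under conditions much milder than those that cleave aryl MOM ethers.

Step 4
Reactants: 7 2-chloro-1,3-dimethoxybenzene
Product: 9 4-chloro-3,5-dimethoxyphenol, via arylboronate 8 (not isolated)
Conditions: [Ir(OMe)(cod)]2 (cat.), 4,4'-di-tert-butyl-2,2'-bipyridine, B2pin2, THF, 80 °C; then Oxone (2KHSO5·KHSO4·K2SO4), acetone–H2O, rt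
Reagents that add atoms: potassium peroxymonosulfate (Oxone), [K+].[O-]S(=O)(=O)OO
Why: Iridium-catalysed C–H borylation is sterically controlled and should take the only hydrogen without an ortho substituent (para to chlorine); oxidation of the boronate in the same flask gives the phenol (one-pot borylation–oxidation).

Step 5
Reactants: 9 4-chloro-3,5-dimethoxyphenol; 6 4-fluoro-3,5-bis(methoxymethoxy)benzaldehyde
Product: 10 4-(4-chloro-3,5-dimethoxyphenoxy)-3,5-bis(methoxymethoxy)benzaldehyde
Conditions: Cs2CO3, DMSO, 100 °C
Reagents that add atoms: none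
Why: Nucleophilic aromatic substitution (addition–elimination) of the fluoride para to the formyl group by an unhindered phenoxide; the small fluorine and the inductive pull of the flanking acetal oxygens should allow attack at the di-ortho-oxygenated carbon that becomes C6.

Step 6
Reactants: 10 4-(4-chloro-3,5-dimethoxyphenoxy)-3,5-bis(methoxymethoxy)benzaldehyde
Product: 12 4-(4-chloro-3,5-dimethoxyphenoxy)-3,5-bis(methoxymethoxy)phenol, via aryl formate 11 (not isolated)
Conditions: mCPBA, NaHCO3, CH2Cl2, 0 °C to rt; then K2CO3, MeOH, rt
Reagents that add atoms: 3-chloroperoxybenzoic acid, OOC(=O)c1cccc(Cl)c1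
Why: Baeyer–Villiger (Dakin-type) oxidation: the electron-rich para-aryloxy aryl group should migrate in preference to hydride, and the formate is methanolysed to the phenol; the bicarbonate buffer protects the MOM ethers.

Step 7
Reactants: 12 4-(4-chloro-3,5-dimethoxyphenoxy)-3,5-bis(methoxymethoxy)phenol
Product: 13 2-(4-chloro-3,5-dimethoxyphenoxy)-5-methoxy-1,3-bis(methoxymethoxy)benzene
Conditions: MeI, K2CO3, acetone, 50 °C
Reagents that add atoms: iodomethane, CI
Why: Williamson O-methylation of the only free phenol fixes the C3 oxygen as a permanent methyl ether.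

Step 8
Reactants: 13 2-(4-chloro-3,5-dimethoxyphenoxy)-5-methoxy-1,3-bis(methoxymethoxy)benzene
Product: 14 2-(4-chloro-3,5-dimethoxyphenoxy)-5-methoxybenzene-1,3-diol (core diol, rings C and E)
Conditions: HCl (conc., cat.), MeOH, 50 °C
Reagents that add atoms: none
Why: Acid-catalysed transacetalisation removes both MOM groups as dimethoxymethane while methyl ethers, the diaryl ether and the aryl chloride are inert; this frees the C1 and C5 hydroxyls.

Step 9
Reactants: 14 core diol; 6 4-fluoro-3,5-bis(methoxymethoxy)benzaldehyde (2.5 equiv)
Product: 15 core bis(aldehyde), 4,4'-{[2-(4-chloro-3,5-dimethoxyphenoxy)-5-methoxy-1,3-phenylene]bis(oxy)}bis[3,5-bis(methoxymethoxy)benzaldehyde]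
Conditions: Cs2CO3, DMSO, 110 °C
Reagents that add atoms: none
Why: Two-fold nucleophilic aromatic substitution of the para-formyl-activated fluoride by the C1 and C5 phenoxides should form both B4–O bonds; it is the reaction type of step 5 with a phenoxide that has one ortho aryloxy group.

Step 10
Reactants: 15 core bis(aldehyde)
Product: 17 core bis(phenol), 4,4'-{[2-(4-chloro-3,5-dimethoxyphenoxy)-5-methoxy-1,3-phenylene]bis(oxy)}bis[3,5-bis(methoxymethoxy)phenol], via bis(aryl formate) 16 (not isolated)
Conditions: mCPBA, NaHCO3, CH2Cl2, 0 °C to rt; then K2CO3, MeOH, rt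
Reagents that add atoms: 3-chloroperoxybenzoic acid, OOC(=O)c1cccc(Cl)c1
Why: Double Baeyer–Villiger (Dakin-type) oxidation as in step 6 turns each formyl group into the B1 hydroxyl; each ring B is now symmetric about its B1–B4 axis.

Step 11
Reactants: 17 core bis(phenol)
Product: 18 core bis(N-isopropylcarbamate) (B1 O-carbamates of 17)
Conditions: i-PrNCO, Et3N (cat.), CH2Cl2, rt
Reagents that add atoms: isopropyl isocyanate, CC(C)N=C=O
Why: Base-catalysed addition of the B1 phenols to the isocyanate gives O-aryl carbamates, the strongest oxygen-based directing groups for lithiation, which can later be removed under mild amine conditions.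

Step 12
Reactants: 18 core bis(N-isopropylcarbamate)
Product: 22 core bis(B6-trimethylsilyl B1-carbamate), via bis(N-silyl carbamate) 19 (not isolated), via dilithio species 20 (not isolated), via bis(C-silyl N-silyl carbamate) 21 (not isolated)
Conditions: TBSOTf, TMEDA, Et2O–THF, 0 °C to rt; n-BuLi, TMEDA, −78 °C; TMSCl, −78 °C to rt; aq. NaHSO4
Reagents that add atoms: chlorotrimethylsilane, C[Si](C)(C)Cl
Why: Carbamate-directed ortho-metalation after in situ N-silylation (which blocks the N–H) should occur at the carbon between the carbamate oxygen and a MOM ether, the most activated C–H of the molecule at −78 °C; B2 and B6 are equivalent, so one lithiation per ring and a silyl chloride quench give one product, and the N-silyl group is lost on acidic work-up.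

Step 13
Reactants: 22 core bis(B6-trimethylsilyl B1-carbamate)
Product: 24 core bis(B1 triflate, B6 trimethylsilyl) with B3 and B5 as MOM ethers, via bis(silylphenol) 23 (not isolated)
Conditions: DBU, Et2NH, MeCN, 40 °C; then PhNTf2, rt
Reagents that add atoms: N-phenylbis(trifluoromethanesulfonimide), O=S(=O)(N(c1ccccc1)S(=O)(=O)C(F)(F)F)C(F)(F)F
Why: Deprotonation of the carbamate N–H triggers E1cB loss of isopropyl isocyanate (trapped by diethylamine as a urea), and the phenoxide is triflated in the same flask; the conditions are too mild for protodesilylation or MOM cleavage.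

Step 14
Reactants: 25 2,4,6-trimethoxybenzaldehyde
Product: 27 2,4,6-trimethoxyphenol, via aryl formate 26 (not isolated)
Conditions: mCPBA, CH2Cl2, 0 °C to rt; then K2CO3, MeOH, rt
Reagents that add atoms: 3-chloroperoxybenzoic acid, OOC(=O)c1cccc(Cl)c1
Why: Baeyer–Villiger (Dakin-type) oxidation; the trimethoxyphenyl group has a very high migratory aptitude, and methanolysis of the formate gives the ring A phenol.

Step 15
Reactants: 24 core bis(B1 triflate, B6 trimethylsilyl); 27 2,4,6-trimethoxyphenol (6 equiv)
Product: 29 six-ring compound with rings A on B1, hydrogen at B6 and MOM ethers at B3 and B5, via bis(aryne) 28 (not isolated)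
Conditions: CsF, MeCN, rt to 40 °C
Reagents that add atoms: none
Why: Fluoride attacks silicon of each 2-(trimethylsilyl)aryl triflate and loss of triflate gives the B1–B6 aryne, one arm after the other. The closest known reaction type is fluoride-induced aryne generation from such triflates with O-arylation of phenols by CsF in acetonitrile. The cesium phenoxide of 27 adds through oxygen to B1 and the B6 aryl anion is protonated by the excess phenol, so two C–O bonds form and B6 ends as C–H. No ring is closed and no stereocentre is created. The selectivity needed is regiochemical: the acetal oxygen at B5 distorts the aryne and stabilises negative charge at the neighbouring B6 inductively, so the nucleophile should go to the distal carbon B1, while hydrogen at B2 exerts no opposing bias. O-arylation should win over C-arylation because both ortho positions and the para position of 27 carry methoxy groups. The aryne is unhindered and very electrophilic, so it should accept a 2,6-disubstituted phenoxide that couples poorly under copper catalysis, and the excess of phenol keeps protonation faster than addition of the aryl anion to a second aryne. MOM ethers, methyl ethers and the aryl chloride are inert to CsF at this temperature.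

Step 16
Reactants: 29 six-ring compound with MOM ethers at B3 and B5
Product: 30 six-ring tetraphenol (B3 and B5 hydroxyls free)
Conditions: HCl (conc., cat.), MeOH–THF, 45 °C
Reagents that add atoms: none
Why: Acid-catalysed transacetalisation removes the four MOM groups as dimethoxymethane; only rings B now carry free phenols.

Step 17
Reactants: 30 six-ring tetraphenol
Product: 31 six-ring bis(B6 iodide) tetraphenol
Conditions: I2 (2.05 equiv), NaHCO3, THF–H2O, 0 °C
Reagents that add atoms: iodine, II
Why: Electrophilic iodination of phenoxides; iodine with bicarbonate should react only with the resorcinol rings B (ortho to one hydroxyl, para to the other) and not with aryl ethers, and the first iodine, meta to the remaining free position, slows a second substitution on the same ring.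

Step 18
Reactants: 31 six-ring bis(B6 iodide) tetraphenol
Product: 32 six-ring bis(B6 iodide) with B3 and B5 as methyl ethers
Conditions: MeI, K2CO3, DMF, rt
Reagents that add atoms: iodomethane, CI
Why: Williamson O-methylation of the four phenols gives a neutral, non-acidic aryl iodide for the hindered coupling under nearly anhydrous conditions.

Step 19
Reactants: 32 six-ring bis(B6 iodide); 33 (2,4,6-trimethoxyphenyl)boronic acid (6 equiv)
Product: 34 eight-ring nonadecamethyl ether (rings D on B6)
Conditions: Pd(OAc)2, SPhos (2-dicyclohexylphosphino-2',6'-dimethoxybiphenyl), K3PO4, toluene–H2O (20:1), 90 °C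
Reagents that add atoms: none
Why: Suzuki–Miyaura coupling with a bulky dialkylbiarylphosphine, the ligand class suited to tetra-ortho-substituted biaryls and 2,6-dimethoxyarylboronic acids; oxidative addition of zerovalent palladium to C–I is far faster than to the hindered, electron-rich C–Cl of ring E, and the excess boronic acid offsets protodeboronation.

Step 20
Reactants: 34 eight-ring nonadecamethyl ether
Product: 35 target compound CNP0275555.0
Conditions: BBr3 (excess), CH2Cl2, −78 °C to rt; then MeOH–H2O, 0 °C, degassed
Reagents that add atoms: none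
Why: Lewis-acid demethylation of aryl methyl ethers (bromide attacks the methyl group of the boron-complexed ether); diaryl ethers, biaryl bonds and the aryl chloride should be inert, and hydrolysis frees the nineteen phenols.

## Compound list

1 | 3,5-dihydroxybenzaldehyde | O=Cc1cc(O)cc(O)c1 | starting material
2 | 3,5-bis(methoxymethoxy)benzaldehyde | COCOc1cc(C=O)cc(OCOC)c1 | intermediate
3 | 1-(dimethoxymethyl)-3,5-bis(methoxymethoxy)benzene | COCOc1cc(C(OC)OC)cc(OCOC)c1 | intermediate
4 | [4-(dimethoxymethyl)-2,6-bis(methoxymethoxy)phenyl]lithium | [Li]c1c(OCOC)cc(C(OC)OC)cc1OCOC | intermediate (not isolated)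
5 | 5-(dimethoxymethyl)-2-fluoro-1,3-bis(methoxymethoxy)benzene | COCOc1cc(C(OC)OC)cc(OCOC)c1F | intermediate (not isolated)
6 | 4-fluoro-3,5-bis(methoxymethoxy)benzaldehyde | COCOc1cc(C=O)cc(OCOC)c1F | intermediate
7 | 2-chloro-1,3-dimethoxybenzene | COc1cccc(OC)c1Cl | starting material
8 | 2-(4-chloro-3,5-dimethoxyphenyl)-4,4,5,5-tetramethyl-1,3,2-dioxaborolane | COc1cc(B2OC(C)(C)C(C)(C)O2)cc(OC)c1Cl | intermediate (not isolated)
9 | 4-chloro-3,5-dimethoxyphenol | COc1cc(O)cc(OC)c1Cl | intermediate
10 | 4-(4-chloro-3,5-dimethoxyphenoxy)-3,5-bis(methoxymethoxy)benzaldehyde | COCOc1cc(C=O)cc(OCOC)c1Oc1cc(OC)c(Cl)c(OC)c1 | intermediate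
11 | 4-(4-chloro-3,5-dimethoxyphenoxy)-3,5-bis(methoxymethoxy)phenyl formate | COCOc1cc(OC=O)cc(OCOC)c1Oc1cc(OC)c(Cl)c(OC)c1 | intermediate (not isolated)
12 | 4-(4-chloro-3,5-dimethoxyphenoxy)-3,5-bis(methoxymethoxy)phenol | COCOc1cc(O)cc(OCOC)c1Oc1cc(OC)c(Cl)c(OC)c1 | intermediate
13 | 2-(4-chloro-3,5-dimethoxyphenoxy)-5-methoxy-1,3-bis(methoxymethoxy)benzene | COCOc1cc(OC)cc(OCOC)c1Oc1cc(OC)c(Cl)c(OC)c1 | intermediate
14 | 2-(4-chloro-3,5-dimethoxyphenoxy)-5-methoxybenzene-1,3-diol (core diol) | COc1cc(O)c(Oc2cc(OC)c(Cl)c(OC)c2)c(O)c1 | intermediate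
15 | core bis(aldehyde): 4,4'-{[2-(4-chloro-3,5-dimethoxyphenoxy)-5-methoxy-1,3-phenylene]bis(oxy)}bis[3,5-bis(methoxymethoxy)benzaldehyde] | COc1cc(Oc2c(OCOC)cc(C=O)cc2OCOC)c(Oc2cc(OC)c(Cl)c(OC)c2)c(Oc2c(OCOC)cc(C=O)cc2OCOC)c1 | intermediate
16 | core bis(aryl formate): diformate of 17 at the B1 oxygens | COc1cc(Oc2c(OCOC)cc(OC=O)cc2OCOC)c(Oc2cc(OC)c(Cl)c(OC)c2)c(Oc2c(OCOC)cc(OC=O)cc2OCOC)c1 | intermediate (not isolated)
17 | core bis(phenol): 4,4'-{[2-(4-chloro-3,5-dimethoxyphenoxy)-5-methoxy-1,3-phenylene]bis(oxy)}bis[3,5-bis(methoxymethoxy)phenol] | COc1cc(Oc2c(OCOC)cc(O)cc2OCOC)c(Oc2cc(OC)c(Cl)c(OC)c2)c(Oc2c(OCOC)cc(O)cc2OCOC)c1 | intermediate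
18 | core bis(N-isopropylcarbamate): B1 O-C(=O)NH-i-Pr on both rings B | COc1cc(Oc2c(OCOC)cc(OC(=O)NC(C)C)cc2OCOC)c(Oc2cc(OC)c(Cl)c(OC)c2)c(Oc2c(OCOC)cc(OC(=O)NC(C)C)cc2OCOC)c1 | intermediate
19 | core bis(N-tert-butyldimethylsilyl-N-isopropylcarbamate) | COc1cc(Oc2c(OCOC)cc(OC(=O)N(C(C)C)[Si](C)(C)C(C)(C)C)cc2OCOC)c(Oc2cc(OC)c(Cl)c(OC)c2)c(Oc2c(OCOC)cc(OC(=O)N(C(C)C)[Si](C)(C)C(C)(C)C)cc2OCOC)c1 | intermediate (not isolated)
20 | B6,B6'-dilithio derivative of 19 | COc1cc(Oc2c(OCOC)cc(OC(=O)N(C(C)C)[Si](C)(C)C(C)(C)C)c([Li])c2OCOC)c(Oc2cc(OC)c(Cl)c(OC)c2)c(Oc2c(OCOC)cc(OC(=O)N(C(C)C)[Si](C)(C)C(C)(C)C)c([Li])c2OCOC)c1 | intermediate (not isolated)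
21 | B6,B6'-bis(trimethylsilyl) derivative of 19 | COc1cc(Oc2c(OCOC)cc(OC(=O)N(C(C)C)[Si](C)(C)C(C)(C)C)c([Si](C)(C)C)c2OCOC)c(Oc2cc(OC)c(Cl)c(OC)c2)c(Oc2c(OCOC)cc(OC(=O)N(C(C)C)[Si](C)(C)C(C)(C)C)c([Si](C)(C)C)c2OCOC)c1 | intermediate (not isolated)
22 | core bis(B6-trimethylsilyl B1 N-isopropylcarbamate) | COc1cc(Oc2c(OCOC)cc(OC(=O)NC(C)C)c([Si](C)(C)C)c2OCOC)c(Oc2cc(OC)c(Cl)c(OC)c2)c(Oc2c(OCOC)cc(OC(=O)NC(C)C)c([Si](C)(C)C)c2OCOC)c1 | intermediate
23 | core bis(B1 phenol, B6 trimethylsilyl) | COc1cc(Oc2c(OCOC)cc(O)c([Si](C)(C)C)c2OCOC)c(Oc2cc(OC)c(Cl)c(OC)c2)c(Oc2c(OCOC)cc(O)c([Si](C)(C)C)c2OCOC)c1 | intermediate (not isolated)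
24 | core bis(B1 triflate, B6 trimethylsilyl) with B3 and B5 as MOM ethers | COc1cc(Oc2c(OCOC)cc(OS(=O)(=O)C(F)(F)F)c([Si](C)(C)C)c2OCOC)c(Oc2cc(OC)c(Cl)c(OC)c2)c(Oc2c(OCOC)cc(OS(=O)(=O)C(F)(F)F)c([Si](C)(C)C)c2OCOC)c1 | intermediate
25 | 2,4,6-trimethoxybenzaldehyde | COc1cc(OC)c(C=O)c(OC)c1 | starting material
26 | 2,4,6-trimethoxyphenyl formate | COc1cc(OC)c(OC=O)c(OC)c1 | intermediate (not isolated)
27 | 2,4,6-trimethoxyphenol | COc1cc(OC)c(O)c(OC)c1 | intermediate
28 | core bis(B1–B6 aryne), drawn with both arynes for bookkeeping; they form and are trapped one at a time | COc1cc(OC2=C(OCOC)C#CC=C2OCOC)c(Oc2cc(OC)c(Cl)c(OC)c2)c(OC2=C(OCOC)C#CC=C2OCOC)c1 | intermediate (not isolated)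
29 | six-ring compound: 2,4,6-trimethoxyphenoxy on B1, H at B6, MOM ethers at B3 and B5 | COc1cc(Oc2c(OCOC)cc(Oc3c(OC)cc(OC)cc3OC)cc2OCOC)c(Oc2cc(OC)c(Cl)c(OC)c2)c(Oc2c(OCOC)cc(Oc3c(OC)cc(OC)cc3OC)cc2OCOC)c1 | intermediate
30 | six-ring tetraphenol (B3 and B5 OH) | COc1cc(Oc2c(O)cc(Oc3c(OC)cc(OC)cc3OC)cc2O)c(Oc2cc(OC)c(Cl)c(OC)c2)c(Oc2c(O)cc(Oc3c(OC)cc(OC)cc3OC)cc2O)c1 | intermediate
31 | six-ring bis(B6 iodide) tetraphenol | COc1cc(Oc2c(O)cc(Oc3c(OC)cc(OC)cc3OC)c(I)c2O)c(Oc2cc(OC)c(Cl)c(OC)c2)c(Oc2c(O)cc(Oc3c(OC)cc(OC)cc3OC)c(I)c2O)c1 | intermediate
32 | six-ring bis(B6 iodide) with B3 and B5 OMe | COc1cc(Oc2c(OC)cc(Oc3c(OC)cc(OC)cc3OC)c(I)c2OC)c(Oc2cc(OC)c(Cl)c(OC)c2)c(Oc2c(OC)cc(Oc3c(OC)cc(OC)cc3OC)c(I)c2OC)c1 | intermediate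
33 | (2,4,6-trimethoxyphenyl)boronic acid | COc1cc(OC)c(B(O)O)c(OC)c1 | starting material
34 | eight-ring nonadecamethyl ether (all nineteen oxygens of 35 as OMe) | COc1cc(Oc2c(OC)cc(Oc3c(OC)cc(OC)cc3OC)c(-c3c(OC)cc(OC)cc3OC)c2OC)c(Oc2cc(OC)c(Cl)c(OC)c2)c(Oc2c(OC)cc(Oc3c(OC)cc(OC)cc3OC)c(-c3c(OC)cc(OC)cc3OC)c2OC)c1 | intermediate
35 | CNP0275555.0 (no stereocentres) | Oc1cc(O)c(Oc2cc(O)c(Oc3cc(O)cc(Oc4c(O)cc(Oc5c(O)cc(O)cc5O)c(-c5c(O)cc(O)cc5O)c4O)c3Oc3cc(O)c(Cl)c(O)c3)c(O)c2-c2c(O)cc(O)cc2O)c(O)c1 | target

## Step count and least certain steps

Total step count: 20. Longest linear sequence: 18 steps (steps 1–3, 5–13, 15–20); steps 4 and 14 are one-step branches.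

**Step 15 (key step).** The aryne may be lost to other pathways: desilylation or S–O cleavage of the triflate without elimination, addition of the B6 aryl anion to a second aryne, or reaction on one arm only. These become more likely because a hindered phenoxide adds slowly.
Fallback, from 17 and 6, back to the route at 29: the polarity is returned to substitution at an activated ring A.
- The MOM groups of 6 are removed (HCl, MeOH) to give 4-fluoro-3,5-dihydroxybenzaldehyde F1.
- F1 is methylated (MeI, K2CO3) to 4-fluoro-3,5-dimethoxybenzaldehyde F2.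
- The B1 phenoxides of 17 displace fluoride from F2 (Cs2CO3, DMSO, 100 °C) to give the six-ring bis(aldehyde) F3.
- Baeyer–Villiger oxidation (mCPBA) gives the bis(formate) F4, and methanolysis gives the six-ring bis(phenol) F5.
- Methylation of F5 (MeI, K2CO3) gives 29.

**Step 9.** Attack at a carbon flanked by two acetal oxygens may be slow, so that the second substitution stalls or the aldehyde degrades at the temperature needed.
Fallback, from 3 and 14, back at 15: copper catalysis with an iodide replaces the uncatalysed substitution.
- Lithiation of 3 as in step 3 and quenching with I2 gives the iodo acetal F6.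
- Hydrolysis (PPTS, acetone–H2O) gives 4-iodo-3,5-bis(methoxymethoxy)benzaldehyde F7.
- Ullmann-type coupling of 14 with F7 (CuI, picolinic acid, K3PO4, DMSO, 90 °C), helped by the chelating ortho acetal oxygens, gives 15.

**Step 12.** The silyl triflate used for N-silylation may activate the MOM acetals, and metalation at other flanked C–H positions of rings C and E or a second silylation of one ring B may erode the yield.
Fallback, from 17, back at 24: halogen–metal exchange replaces deprotonation.
- Ortho-bromination of the B1 phenols (NBS, i-Pr2NH cat., CH2Cl2, −78 °C) gives the bis(2-bromophenol) F8.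
- Silylation on oxygen (HMDS, THF, reflux) gives the bis(trimethylsilyl ether) F9.
- n-BuLi at −78 °C effects bromine–lithium exchange and 1,3-migration of silicon from oxygen to carbon (retro-Brook), giving the dilithium salt of 23.
- Tf2O in the same flask gives 24.

**Step 19.** Protodeboronation of the electron-rich boronic acid may outrun the slow transmetalation at the tetra-ortho stage, and palladium may insert into the ring E C–Cl bond once the iodide is used up.
Fallback, from 32, back at 34: an organozinc made by deprotonation replaces the boronic acid, at a lower temperature.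
- Purchased 1,3,5-trimethoxybenzene is lithiated (n-BuLi, THF, 0 °C) to (2,4,6-trimethoxyphenyl)lithium F10.
- Transmetalation with ZnCl2 gives (2,4,6-trimethoxyphenyl)zinc chloride F11.
- Negishi coupling of F11 with 32 (Pd(OAc)2, 2-dicyclohexylphosphino-2',6'-diisopropoxybiphenyl, THF, 60 °C) gives 34.

**Step 20.** Cleavage of nineteen ethers may stop short, and the free polyphenol may oxidise during work-up and chromatography.
Fallback, from 34, back at 35: the crude product is isolated as a derivative.
- The crude demethylation product is acetylated (Ac2O, pyridine) to the nonadeca-acetate F12, which is stable and can be purified on silica; partly methylated material is separated at this stage.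
- Deacetylation (NaOMe, MeOH, degassed, then acidic resin) gives 35.

## Further compounds

F1 | step 15 | 4-fluoro-3,5-dihydroxybenzaldehyde | O=Cc1cc(O)c(F)c(O)c1
F2 | step 15 | 4-fluoro-3,5-dimethoxybenzaldehyde | COc1cc(C=O)cc(OC)c1F
F3 | step 15 | six-ring bis(aldehyde): 4-formyl-2,6-dimethoxyphenoxy on B1 of both rings B, MOM ethers at B3 and B5 | COc1cc(Oc2c(OCOC)cc(Oc3c(OC)cc(C=O)cc3OC)cc2OCOC)c(Oc2cc(OC)c(Cl)c(OC)c2)c(Oc2c(OCOC)cc(Oc3c(OC)cc(C=O)cc3OC)cc2OCOC)c1
F4 | step 15 | six-ring bis(formate) from F3 | COc1cc(Oc2c(OCOC)cc(Oc3c(OC)cc(OC=O)cc3OC)cc2OCOC)c(Oc2cc(OC)c(Cl)c(OC)c2)c(Oc2c(OCOC)cc(Oc3c(OC)cc(OC=O)cc3OC)cc2OCOC)c1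
F5 | step 15 | six-ring bis(phenol): 4-hydroxy-2,6-dimethoxyphenoxy on B1 of both rings B | COc1cc(Oc2c(OCOC)cc(Oc3c(OC)cc(O)cc3OC)cc2OCOC)c(Oc2cc(OC)c(Cl)c(OC)c2)c(Oc2c(OCOC)cc(Oc3c(OC)cc(O)cc3OC)cc2OCOC)c1
F6 | step 9 | 5-(dimethoxymethyl)-2-iodo-1,3-bis(methoxymethoxy)benzene | COCOc1cc(C(OC)OC)cc(OCOC)c1I
F7 | step 9 | 4-iodo-3,5-bis(methoxymethoxy)benzaldehyde | COCOc1cc(C=O)cc(OCOC)c1I
F8 | step 12 | core bis(B1 phenol, B6 bromide) with MOM ethers at B3 and B5 | COc1cc(Oc2c(OCOC)cc(O)c(Br)c2OCOC)c(Oc2cc(OC)c(Cl)c(OC)c2)c(Oc2c(OCOC)cc(O)c(Br)c2OCOC)c1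
F9 | step 12 | core bis(B1 trimethylsilyl ether, B6 bromide) | COc1cc(Oc2c(OCOC)cc(O[Si](C)(C)C)c(Br)c2OCOC)c(Oc2cc(OC)c(Cl)c(OC)c2)c(Oc2c(OCOC)cc(O[Si](C)(C)C)c(Br)c2OCOC)c1
F10 | step 19 | (2,4,6-trimethoxyphenyl)lithium | COc1cc(OC)c([Li])c(OC)c1
F11 | step 19 | (2,4,6-trimethoxyphenyl)zinc chloride | COc1cc(OC)c([Zn]Cl)c(OC)c1
F12 | step 20 | nonadeca-acetate of 35 | CC(=O)Oc1cc(OC(C)=O)c(Oc2cc(OC(C)=O)c(Oc3cc(OC(C)=O)cc(Oc4c(OC(C)=O)cc(Oc5c(OC(C)=O)cc(OC(C)=O)cc5OC(C)=O)c(-c5c(OC(C)=O)cc(OC(C)=O)cc5OC(C)=O)c4OC(C)=O)c3Oc3cc(OC(C)=O)c(Cl)c(OC(C)=O)c3)c(OC(C)=O)c2-c2c(OC(C)=O)cc(OC(C)=O)cc2OC(C)=O)c(OC(C)=O)c1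
A1 | alternative 1 | eight-ring compound with both rings D as free phloroglucinols, all other oxygens as methyl ethers | COc1cc(Oc2c(OC)cc(Oc3c(OC)cc(OC)cc3OC)c(-c3c(O)cc(O)cc3O)c2OC)c(Oc2cc(OC)c(Cl)c(OC)c2)c(Oc2c(OC)cc(Oc3c(OC)cc(OC)cc3OC)c(-c3c(O)cc(O)cc3O)c2OC)c1
A2 | alternative 1 | six-ring bis(methyl 6-aryl-3,5-dioxohexanoate), chains on B6 | COc1cc(Oc2c(OC)cc(Oc3c(OC)cc(OC)cc3OC)c(CC(=O)CC(=O)CC(=O)OC)c2OC)c(Oc2cc(OC)c(Cl)c(OC)c2)c(Oc2c(OC)cc(Oc3c(OC)cc(OC)cc3OC)c(CC(=O)CC(=O)CC(=O)OC)c2OC)c1
A3 | alternative 2 | eight-ring compound with B5 hydroxyls free and B3 ethoxy | COc1cc(Oc2c(OCC)cc(Oc3c(OC)cc(OC)cc3OC)c(-c3c(OC)cc(OC)cc3OC)c2O)c(Oc2cc(OC)c(Cl)c(OC)c2)c(Oc2c(OCC)cc(Oc3c(OC)cc(OC)cc3OC)c(-c3c(OC)cc(OC)cc3OC)c2O)c1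
A4 | alternative 2 | core bis(3-ethoxy-4-aryloxycyclobut-2-en-1-one), mixture of stereoisomers at the two ring sp3 carbons | COc1cc(OC2C(=O)C=C2OCC)c(Oc2cc(OC)c(Cl)c(OC)c2)c(OC2C(=O)C=C2OCC)c1
A5 | alternative 2 | 1,3,5-trimethoxy-2-[(2,4,6-trimethoxyphenyl)ethynyloxy]benzene (ynol ether carrying rings A and D) | COc1cc(OC)c(C#COc2c(OC)cc(OC)cc2OC)c(OC)c1
A6 | alternative 3 | diethyl 5-(4-chloro-3,5-dimethoxyphenoxy)-2,4,6-trihydroxybenzene-1,3-dicarboxylate | CCOC(=O)c1c(O)c(C(=O)OCC)c(O)c(Oc2cc(OC)c(Cl)c(OC)c2)c1O
A7 | alternative 3 | diethyl 2-(4-chloro-3,5-dimethoxyphenoxy)malonate | CCOC(=O)C(Oc1cc(OC)c(Cl)c(OC)c1)C(=O)OCC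
A8 | alternative 3 | diethyl 1,3-acetonedicarboxylate | CCOC(=O)CC(=O)CC(=O)OCC
A9 | alternative 3 | 2-(4-chloro-3,5-dimethoxyphenoxy)benzene-1,3,5-triol | COc1cc(Oc2c(O)cc(O)cc2O)cc(OC)c1Cl
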